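**Retrosynthetic overview**

1. The strategy rests on the cyclohexane ring (C5a, C6, C7, C8, C9, C9a). The O1-bearing C9a and the Br-bearing C7 are 1,4-related and trans, so the bromide must come by inversion of an axial C7–OH that is cis to O1. These two cis C–O bonds are the termini of a ring diene C9a=C9–C8=C7.
2. Palisadin B 26 ⇐ diol 24 (double Appel bromination, C7 inverted) ⇐ exocyclic enol ether 21 (hydroboration sets C2) ⇐ enoate lactone 20 ⇐ RCM of methacrylate 19, which closes the oxepene ring (O1, C2, C3, C4, C5, C5a, C9a) last.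
3. 19 ⇐ trans-fused γ-lactone 13, a temporary ring that ties up C9a–OH and the C5 arm and leaves only C7–OH free ⇐ cis-1,4-diol ⇐ endoperoxide 11 ⇐ diene 9 + singlet oxygen ([4+2]).
4. 9 ⇐ enone 1 by CBS reduction, Johnson–Claisen rearrangement (C5a by 1,3-chirality transfer), allylic oxidation, kinetic dienyl triflate and Pd/formate reduction.
5. Ring order: carbocycle (present from 1) → 2,3-dioxabicyclo[2.2.2]octene (temporary) → γ-lactone (temporary) → oxepene.

Key step: step 6

Remark on availability: 2,4,4-trimethylcyclohex-2-en-1-one (1) is treated as purchasable; if it must be made, acid-catalysed annulation of isobutyraldehyde with ethyl vinyl ketone should give it in one operation.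
Remark on locants: O1 and C2–C9a in the text are the 1-benzoxepine locants of the target, also for earlier intermediates.

**Route**

Step 1
Reactants: 1 2,4,4-trimethylcyclohex-2-en-1-one
Product: 2 (R)-2,4,4-trimethylcyclohex-2-en-1-ol
Conditions: (S)-Me-CBS (10 mol %), BH3·SMe2, THF, −20 °C; MeOH quench
Reagents that add atoms: none
Why: Corey–Bakshi–Shibata reduction, in which the α-methyl-substituted alkenyl side of the enone acts as the large group, so the (S)-catalyst should deliver hydride to the face that gives the (R)-allylic alcohol (stereocentre set by catalyst control).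

Step 2
Reactants: 2 (R)-2,4,4-trimethylcyclohex-2-en-1-ol; 3 triethyl orthoacetate
Product: 5 ethyl 2-[(1S)-2,6,6-trimethylcyclohex-2-en-1-yl]acetate, via mixed ketene acetal 4 (not isolated)
Conditions: MeC(OEt)3 (excess), EtCO2H (cat.), 140 °C, EtOH distilled off
Reagents that add atoms: triethyl orthoacetate (3), CC(OCC)(OCC)OCC
Why: Johnson–Claisen rearrangement, in which ketene acetal 4 rearranges suprafacially through a six-membered transition state, so the carbinol configuration of 2 is transferred to the new C–C bond on the same ring face (this sets C5a), with the bond forming anti to the pseudo-axial methyl of the neighbouring gem-dimethyl group.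

Step 3
Reactants: 5 ethyl 2-[(1S)-2,6,6-trimethylcyclohex-2-en-1-yl]acetate
Product: 6 ethyl 2-[(1S)-2,6,6-trimethyl-4-oxocyclohex-2-en-1-yl]acetate
Conditions: Rh2(cap)4 (1 mol %), t-BuOOH (aq., 5 equiv), K2CO3, CH2Cl2, rt
Reagents that add atoms: tert-butyl hydroperoxide, CC(C)(C)OO
Why: Allylic C–H oxidation of a trisubstituted cyclohexene to the enone (the transformation known for α-ionone-type rings), which should take the only allylic ring methylene, leave the hindered tertiary allylic C–H alone and be mild enough not to enolise toward the γ stereocentre.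

Step 4
Reactants: 6 ethyl 2-[(1S)-2,6,6-trimethyl-4-oxocyclohex-2-en-1-yl]acetate
Product: 8 ethyl 2-[(1R)-2,6,6-trimethyl-4-{[(trifluoromethyl)sulfonyl]oxy}cyclohexa-2,4-dien-1-yl]acetate, via lithium dienolate 7 (not isolated)
Conditions: LiHMDS (1.1 equiv), THF, −78 °C; then PhNTf2, −78 → 0 °C
Reagents that add atoms: N-phenylbis(trifluoromethanesulfonimide), O=S(=O)(N(c1ccccc1)S(=O)(=O)C(F)(F)F)C(F)(F)F
Why: Kinetic α′-deprotonation of the enone at −78 °C should give the cross-conjugated dienolate 7 (the ketone is far more acidic than the ester and the γ C–H of the stereocentre is not touched), which the triflimide O-sulfonylates to the dienyl triflate.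

Step 5
Reactants: 8 ethyl 2-[(1R)-2,6,6-trimethyl-4-{[(trifluoromethyl)sulfonyl]oxy}cyclohexa-2,4-dien-1-yl]acetate
Product: 9 ethyl 2-[(1R)-2,6,6-trimethylcyclohexa-2,4-dien-1-yl]acetate
Conditions: Pd(OAc)2 (5 mol %), PPh3 (10 mol %), HCO2H, n-Bu3N, DMF, 60 °C
Reagents that add atoms: none
Why: Palladium-catalysed formate reduction of an enol triflate (oxidative addition, formate exchange, decarboxylation to Pd–H, reductive elimination) replaces C–OTf by C–H without moving the double bonds and should give the conjugated ring diene well below the temperature of [1,5]-hydrogen shifts.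

Step 6
Reactants: 9 ethyl 2-[(1R)-2,6,6-trimethylcyclohexa-2,4-dien-1-yl]acetate; 10 dioxygen
Product: 11 ethyl 2-[(1S,4R,8S)-1,7,7-trimethyl-2,3-dioxabicyclo[2.2.2]oct-5-en-8-yl]acetate
Conditions: O2, tetraphenylporphyrin (cat.), CH2Cl2, white-light irradiation, −40 °C
Reagents that add atoms: dioxygen (10), O=O
Why: Photosensitised singlet oxygen adds to the ring diene C9a=C9–C8=C7 of 9 in a concerted suprafacial [4+2] cycloaddition that forms the C9a–O and C7–O bonds together; the closest known case is the photooxygenation of α-terpinene-type cyclohexa-1,3-dienes to ascaridole-type endoperoxides. The 1,2-dioxene ring closes as the two-atom peroxide bridge of a 2,3-dioxabicyclo[2.2.2]oct-5-ene, a bridging cycloaddition closure in which both diene termini are attacked from the same face. The new stereocentres C9a and C7 are therefore cis to each other by suprafaciality, and their configuration relative to C5a is controlled by C5a itself: the nearly planar diene has a C5a–H face and a C5a–CH2CO2Et face, and the gem-dimethyl group at C6 puts one methyl on each face and adds no bias, so oxygen should enter anti to the arm. The step needs this facial selectivity and needs [4+2] to win over the ene reaction of the trisubstituted alkene; the first is secured by the allylic stereocentre next to the C9a terminus, the second by the s-cis geometry that the ring imposes on the diene. The ester is inert, and the absence of base at low temperature should prevent Kornblum–DeLaMare opening of the peroxide.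

Step 7
Reactants: 11 ethyl 2-[(1S,4R,8S)-1,7,7-trimethyl-2,3-dioxabicyclo[2.2.2]oct-5-en-8-yl]acetate
Product: 13 (3aS,5R,7aS)-5-hydroxy-4,4,7a-trimethylhexahydro-1-benzofuran-2(3H)-one, via diol ester 12 (not isolated)
Conditions: H2 (1 atm), PtO2 (cat.), EtOAc, rt; filter; then PPTS (cat.), PhMe, 80 °C
Reagents that add atoms: none
Why: Catalytic hydrogenation cleaves the O–O bond and saturates the alkene without touching either C–O bond (as in ascaridole to cis-terpin), so cis-1,4-diol 12 keeps the peroxide configuration, and acid-catalysed 5-exo-trig transesterification then closes the trans-fused γ-lactone between the equatorial C9a–OH and the equatorial acetate arm, leaving the axial C7–OH (trans to the arm, unable to lactonise) as the only free hydroxyl.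

Step 8
Reactants: 13 (3aS,5R,7aS)-5-hydroxy-4,4,7a-trimethylhexahydro-1-benzofuran-2(3H)-one
Product: 14 (3aS,5R,7aS)-5-[(tert-butyldimethylsilyl)oxy]-4,4,7a-trimethylhexahydro-1-benzofuran-2(3H)-one
Conditions: TBSOTf, 2,6-lutidine, CH2Cl2, 0 °C
Reagents that add atoms: tert-butyldimethylsilyl trifluoromethanesulfonate, CC(C)(C)[Si](C)(C)OS(=O)(=O)C(F)(F)F
Why: Silylation of a hindered secondary alcohol with a silyl triflate and a hindered pyridine base, straightforward here because no other hydroxyl is present.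

Step 9
Reactants: 14 (3aS,5R,7aS)-5-[(tert-butyldimethylsilyl)oxy]-4,4,7a-trimethylhexahydro-1-benzofuran-2(3H)-one
Product: 15 (3aS,5R,7aS)-5-[(tert-butyldimethylsilyl)oxy]-4,4,7a-trimethyloctahydro-1-benzofuran-2-ol (lactol, anomer mixture)
Conditions: DIBAL-H (1.1 equiv), CH2Cl2, −78 °C; Rochelle salt work-up
Reagents that add atoms: none
Why: DIBAL-H half-reduction of a γ-lactone at −78 °C stops at the tetrahedral aluminium hemiacetal, which gives the lactol on work-up while the silyl ether stays intact.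

Step 10
Reactants: 15 (3aS,5R,7aS)-5-[(tert-butyldimethylsilyl)oxy]-4,4,7a-trimethyloctahydro-1-benzofuran-2-ol
Product: 16 (1S,2S,4R)-4-[(tert-butyldimethylsilyl)oxy]-1,3,3-trimethyl-2-(prop-2-en-1-yl)cyclohexan-1-ol
Conditions: Ph3PCH3Br (4 equiv), KOt-Bu (3.8 equiv), THF, 0 → 45 °C
Reagents that add atoms: methyltriphenylphosphonium bromide, C[P+](c1ccccc1)(c1ccccc1)c1ccccc1.[Br-]
Why: Wittig methylenation of a lactol through its open hydroxy-aldehyde form with excess unstabilised ylide turns the arm into the allyl group and releases the tertiary C9a–OH exactly when it is needed.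

Step 11
Reactants: 16 (1S,2S,4R)-4-[(tert-butyldimethylsilyl)oxy]-1,3,3-trimethyl-2-(prop-2-en-1-yl)cyclohexan-1-ol; 17 methacryloyl chloride
Product: 19 (1S,2S,4R)-4-[(tert-butyldimethylsilyl)oxy]-1,3,3-trimethyl-2-(prop-2-en-1-yl)cyclohexyl 2-methylprop-2-enoate, via lithium alkoxide 18 (not isolated)
Conditions: n-BuLi (1.05 equiv), THF, −78 °C; then methacryloyl chloride, −78 → 0 °C
Reagents that add atoms: methacryloyl chloride (17), CC(=C)C(Cl)=O
Why: Acylation of a tertiary alcohol as its lithium alkoxide with an acid chloride is the dependable way to esterify a hindered tertiary hydroxyl, and it fixes the O1–C2 bond before any conjugated acceptor exists in the molecule, so O1 cannot later close a five-membered ring at C4.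

Step 12
Reactants: 19 (1S,2S,4R)-4-[(tert-butyldimethylsilyl)oxy]-1,3,3-trimethyl-2-(prop-2-en-1-yl)cyclohexyl 2-methylprop-2-enoate
Product: 20 (5aS,7R,9aS)-7-[(tert-butyldimethylsilyl)oxy]-3,6,6,9a-tetramethyl-5a,6,7,8,9,9a-hexahydro-1-benzoxepin-2(5H)-one
Conditions: Grubbs II (10 mol %), PhMe (2 mM), 80 °C, argon sparge
Reagents that add atoms: none
Why: Ring-closing olefin metathesis, in which the ruthenium carbene initiates on the monosubstituted allyl alkene and closes onto the methacrylate to give the trisubstituted C3=C4 bond (necessarily Z in a seven-membered ring), helped by the trans-diequatorial arms on the chair and driven by loss of ethylene.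

Step 13
Reactants: 20 (5aS,7R,9aS)-7-[(tert-butyldimethylsilyl)oxy]-3,6,6,9a-tetramethyl-5a,6,7,8,9,9a-hexahydro-1-benzoxepin-2(5H)-one
Product: 21 (5aS,7R,9aS)-7-[(tert-butyldimethylsilyl)oxy]-3,6,6,9a-tetramethyl-2-methylidene-2,5,5a,6,7,8,9,9a-octahydro-1-benzoxepine
Conditions: Cp2TiMe2 (3 equiv), PhMe, 75 °C, dark; filtration through basic alumina, used at once
Reagents that add atoms: dimethyltitanocene, C[Ti](C)(C1C=CC=C1)C1C=CC=C1
Why: Petasis carbonyl methylenation (Cp2Ti=CH2, oxatitanacyclobutane, loss of titanocene oxide) converts lactones, including conjugated ones, into exocyclic enol ethers under non-acidic, non-basic conditions that leave the silyl ether and the ring alkene in place.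

Step 14
Reactants: 21 (5aS,7R,9aS)-7-[(tert-butyldimethylsilyl)oxy]-3,6,6,9a-tetramethyl-2-methylidene-2,5,5a,6,7,8,9,9a-octahydro-1-benzoxepine
Product: 23 [(2R,5aS,7R,9aS)-7-[(tert-butyldimethylsilyl)oxy]-3,6,6,9a-tetramethyl-2,5,5a,6,7,8,9,9a-octahydro-1-benzoxepin-2-yl]methanol, via B-alkyl-9-BBN adduct 22 (not isolated)
Conditions: 9-BBN (2 equiv), THF, 0 °C → rt; then 3 M NaOH, 30% H2O2, 0 °C → rt
Reagents that add atoms: hydrogen peroxide, OO
Why: Hydroboration–oxidation as used for exocyclic enol ethers, in which 9-BBN adds to the 1,1-disubstituted enol ether alkene (boron on the terminal carbon, β to oxygen) in preference to the hindered trisubstituted ring alkene and delivers hydrogen to C2 from the face opposite the pseudo-axial C9a methyl, which should set (2S) in 22 with the CH2 group cis to that methyl before oxidation with retention at carbon.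

Step 15
Reactants: 23 [(2R,5aS,7R,9aS)-7-[(tert-butyldimethylsilyl)oxy]-3,6,6,9a-tetramethyl-2,5,5a,6,7,8,9,9a-octahydro-1-benzoxepin-2-yl]methanol
Product: 24 (2R,5aS,7R,9aS)-2-(hydroxymethyl)-3,6,6,9a-tetramethyl-2,5,5a,6,7,8,9,9a-octahydro-1-benzoxepin-7-ol
Conditions: TBAF (3 equiv), THF, 50 °C
Reagents that add atoms: none
Why: Fluoride cleavage of the secondary silyl ether, with nothing else in the molecule labile to fluoride.

Step 16
Reactants: 24 (2R,5aS,7R,9aS)-2-(hydroxymethyl)-3,6,6,9a-tetramethyl-2,5,5a,6,7,8,9,9a-octahydro-1-benzoxepin-7-ol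
Product: 26 palisadin B [(2R,5aS,7S,9aS)-7-bromo-2-(bromomethyl)-3,6,6,9a-tetramethyl-2,5,5a,6,7,8,9,9a-octahydro-1-benzoxepine], via bromo alcohol 25 (not isolated)
Conditions: CBr4 (4 equiv), PPh3 (4.2 equiv), pyridine, CH2Cl2, 0 → 40 °C
Reagents that add atoms: carbon tetrabromide, BrC(Br)(Br)Br
Why: Appel reaction, in which both hydroxyls become alkoxyphosphonium ions and bromide displaces the primary one first (25) and then the axial C7 one by SN2 with inversion along the equatorial trajectory to give the equatorial (7S) bromide, while O1, on the same face as the leaving group, cannot participate.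

**Compound list**

1 | 2,4,4-trimethylcyclohex-2-en-1-one | CC1=CC(C)(C)CCC1=O | starting material
2 | (R)-2,4,4-trimethylcyclohex-2-en-1-ol | CC1=CC(C)(C)CC[C@H]1O | intermediate
3 | triethyl orthoacetate | CC(OCC)(OCC)OCC | starting material
4 | 1-ethoxyethenyl (1R)-2,4,4-trimethylcyclohex-2-en-1-yl ether (mixed ketene acetal) | CC1=CC(C)(C)CC[C@H]1OC(=C)OCC | intermediate (not isolated)
5 | ethyl 2-[(1S)-2,6,6-trimethylcyclohex-2-en-1-yl]acetate | CCOC(=O)C[C@H]1C(C)(C)CCC=C1C | intermediate
6 | ethyl 2-[(1S)-2,6,6-trimethyl-4-oxocyclohex-2-en-1-yl]acetate | CCOC(=O)C[C@H]1C(C)(C)CC(=O)C=C1C | intermediate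
7 | lithium (4R)-4-(2-ethoxy-2-oxoethyl)-3,3,5-trimethylcyclohexa-1,5-dien-1-olate | CCOC(=O)C[C@H]1C(C)(C)C=C(O[Li])C=C1C | intermediate (not isolated)
8 | ethyl 2-[(1R)-2,6,6-trimethyl-4-{[(trifluoromethyl)sulfonyl]oxy}cyclohexa-2,4-dien-1-yl]acetate | CCOC(=O)C[C@H]1C(C)(C)C=C(OS(=O)(=O)C(F)(F)F)C=C1C | intermediate
9 | ethyl 2-[(1R)-2,6,6-trimethylcyclohexa-2,4-dien-1-yl]acetate | CCOC(=O)C[C@H]1C(C)(C)C=CC=C1C | intermediate
10 | dioxygen | O=O | starting material
11 | ethyl 2-[(1S,4R,8S)-1,7,7-trimethyl-2,3-dioxabicyclo[2.2.2]oct-5-en-8-yl]acetate | CCOC(=O)C[C@H]1C(C)(C)[C@H]2C=C[C@]1(C)OO2 | intermediate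
12 | ethyl 2-[(1S,2S,5R)-2,5-dihydroxy-2,6,6-trimethylcyclohexyl]acetate | CCOC(=O)C[C@H]1C(C)(C)[C@H](O)CC[C@]1(C)O | intermediate (not isolated)
13 | (3aS,5R,7aS)-5-hydroxy-4,4,7a-trimethylhexahydro-1-benzofuran-2(3H)-one | O=C1C[C@H]2C(C)(C)[C@H](O)CC[C@]2(C)O1 | intermediate
14 | (3aS,5R,7aS)-5-[(tert-butyldimethylsilyl)oxy]-4,4,7a-trimethylhexahydro-1-benzofuran-2(3H)-one | O=C1C[C@H]2C(C)(C)[C@H](O[Si](C)(C)C(C)(C)C)CC[C@]2(C)O1 | intermediate
15 | (3aS,5R,7aS)-5-[(tert-butyldimethylsilyl)oxy]-4,4,7a-trimethyloctahydro-1-benzofuran-2-ol (anomer mixture) | OC1C[C@H]2C(C)(C)[C@H](O[Si](C)(C)C(C)(C)C)CC[C@]2(C)O1 | intermediate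
16 | (1S,2S,4R)-4-[(tert-butyldimethylsilyl)oxy]-1,3,3-trimethyl-2-(prop-2-en-1-yl)cyclohexan-1-ol | C=CC[C@H]1C(C)(C)[C@H](O[Si](C)(C)C(C)(C)C)CC[C@]1(C)O | intermediate
17 | methacryloyl chloride | CC(=C)C(Cl)=O | starting material
18 | lithium (1S,2S,4R)-4-[(tert-butyldimethylsilyl)oxy]-1,3,3-trimethyl-2-(prop-2-en-1-yl)cyclohexan-1-olate | C=CC[C@H]1C(C)(C)[C@H](O[Si](C)(C)C(C)(C)C)CC[C@]1(C)O[Li] | intermediate (not isolated)
19 | (1S,2S,4R)-4-[(tert-butyldimethylsilyl)oxy]-1,3,3-trimethyl-2-(prop-2-en-1-yl)cyclohexyl 2-methylprop-2-enoate | C=CC[C@H]1C(C)(C)[C@H](O[Si](C)(C)C(C)(C)C)CC[C@]1(C)OC(=O)C(C)=C | intermediate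
20 | (5aS,7R,9aS)-7-[(tert-butyldimethylsilyl)oxy]-3,6,6,9a-tetramethyl-5a,6,7,8,9,9a-hexahydro-1-benzoxepin-2(5H)-one | CC1=CC[C@H]2C(C)(C)[C@H](O[Si](C)(C)C(C)(C)C)CC[C@]2(C)OC1=O | intermediate
21 | (5aS,7R,9aS)-7-[(tert-butyldimethylsilyl)oxy]-3,6,6,9a-tetramethyl-2-methylidene-2,5,5a,6,7,8,9,9a-octahydro-1-benzoxepine | CC1=CC[C@H]2C(C)(C)[C@H](O[Si](C)(C)C(C)(C)C)CC[C@]2(C)OC1=C | intermediate
22 | 9-{[(2S,5aS,7R,9aS)-7-[(tert-butyldimethylsilyl)oxy]-3,6,6,9a-tetramethyl-2,5,5a,6,7,8,9,9a-octahydro-1-benzoxepin-2-yl]methyl}-9-borabicyclo[3.3.1]nonane | CC1=CC[C@H]2C(C)(C)[C@H](O[Si](C)(C)C(C)(C)C)CC[C@]2(C)O[C@H]1CB1C2CCCC1CCC2 | intermediate (not isolated)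
23 | [(2R,5aS,7R,9aS)-7-[(tert-butyldimethylsilyl)oxy]-3,6,6,9a-tetramethyl-2,5,5a,6,7,8,9,9a-octahydro-1-benzoxepin-2-yl]methanol | CC1=CC[C@H]2C(C)(C)[C@H](O[Si](C)(C)C(C)(C)C)CC[C@]2(C)O[C@H]1CO | intermediate
24 | (2R,5aS,7R,9aS)-2-(hydroxymethyl)-3,6,6,9a-tetramethyl-2,5,5a,6,7,8,9,9a-octahydro-1-benzoxepin-7-ol | CC1=CC[C@H]2C(C)(C)[C@H](O)CC[C@]2(C)O[C@H]1CO | intermediate
25 | (2R,5aS,7R,9aS)-2-(bromomethyl)-3,6,6,9a-tetramethyl-2,5,5a,6,7,8,9,9a-octahydro-1-benzoxepin-7-ol | CC1=CC[C@H]2C(C)(C)[C@H](O)CC[C@]2(C)O[C@H]1CBr | intermediate (not isolated)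
26 | palisadin B, (2R,5aS,7S,9aS)-7-bromo-2-(bromomethyl)-3,6,6,9a-tetramethyl-2,5,5a,6,7,8,9,9a-octahydro-1-benzoxepine | CC1=CC[C@H]2C(C)(C)[C@@H](Br)CC[C@]2(C)O[C@H]1CBr | target

**Step count**

Total: 16 steps. Longest linear sequence: 16 steps (the route is fully linear from 1).

**Steps most likely to fail**

Step 6 (photooxygenation). Oxygen may add to both faces of the diene with little discrimination, the reaction may divert into the ene mode and give allylic hydroperoxides, or the peroxide may rearrange on handling. The fallback sets out from 9 and returns at 12; it introduces the two C–O bonds one after the other. Epoxidation of the more electron-rich trisubstituted alkene of 9 (mCPBA, NaHCO3, CH2Cl2, −20 °C), anti to the acetate arm, should give the vinyl epoxide ethyl 2-[(1R,2S,6S)-1,3,3-trimethyl-7-oxabicyclo[4.1.0]hept-4-en-2-yl]acetate F1. Pd(PPh3)4-catalysed 1,4-addition of acetic acid (ionisation anti to the epoxide oxygen, acetate attack anti to palladium, hence net cis) should give ethyl 2-[(1S,2S,5R)-5-acetoxy-2-hydroxy-2,6,6-trimethylcyclohex-3-en-1-yl]acetate F2. Hydrogenation (H2, PtO2, EtOAc) gives ethyl 2-[(1S,2S,5R)-5-acetoxy-2-hydroxy-2,6,6-trimethylcyclohexyl]acetate F3, and ethanolysis of the acetate (K2CO3, EtOH) gives diol ester 12, which is lactonised as in step 7.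

Step 12 (ring-closing metathesis). The ruthenium alkylidene formed at the allyl group may fail to engage the hindered 1,1-disubstituted acrylate, so that oligomerisation through the allyl ends takes over, or the tertiary ester may not reach the s-cis geometry that a seven-membered lactone needs. The fallback sets out from 16 and returns at 20; it closes the ring by an intramolecular Horner–Wadsworth–Emmons reaction. Esterification of 16 with 2-(diethoxyphosphoryl)propanoic acid (DCC, DMAP, CH2Cl2; acylation through the phosphonoketene suits hindered alcohols) should give (1S,2S,4R)-4-[(tert-butyldimethylsilyl)oxy]-1,3,3-trimethyl-2-(prop-2-en-1-yl)cyclohexyl 2-(diethoxyphosphoryl)propanoate F4. Ozonolysis of the terminal alkene (O3, CH2Cl2, −78 °C; PPh3) gives (1S,2S,4R)-4-[(tert-butyldimethylsilyl)oxy]-1,3,3-trimethyl-2-(2-oxoethyl)cyclohexyl 2-(diethoxyphosphoryl)propanoate F5. Masamune–Roush cyclisation (LiCl, DBU, MeCN, high dilution) then forms the C3=C4 bond, Z by ring constraint, to give 20.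

Step 16 (bromination at C7). At the neopentyl C7, bromide attack is slow, so E2 loss of the axial alkoxyphosphonium with the axial C8–H, or migration of the anti-periplanar axial C6 methyl, may outrun substitution. The fallback sets out from 24 and returns at 26; it separates the two brominations and activates C7 as an isolable sulfonate. The Appel reaction is run with 1.1 equiv of CBr4/PPh3 at 0 °C and stopped at bromo alcohol 25, which is isolated. Triflation (Tf2O, pyridine, CH2Cl2, −30 °C) gives (2R,5aS,7R,9aS)-2-(bromomethyl)-3,6,6,9a-tetramethyl-2,5,5a,6,7,8,9,9a-octahydro-1-benzoxepin-7-yl trifluoromethanesulfonate F6. Displacement with n-Bu4NBr in toluene (0 °C → rt), a non-ionising medium that favours SN2 inversion over ionisation, should give 26.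

**Further compounds**

F1 | step 6 | ethyl 2-[(1R,2S,6S)-1,3,3-trimethyl-7-oxabicyclo[4.1.0]hept-4-en-2-yl]acetate | CCOC(=O)C[C@H]1C(C)(C)C=C[C@@H]2O[C@]12C
F2 | step 6 | ethyl 2-[(1S,2S,5R)-5-acetoxy-2-hydroxy-2,6,6-trimethylcyclohex-3-en-1-yl]acetate | CCOC(=O)C[C@H]1C(C)(C)[C@H](OC(C)=O)C=C[C@]1(C)O
F3 | step 6 | ethyl 2-[(1S,2S,5R)-5-acetoxy-2-hydroxy-2,6,6-trimethylcyclohexyl]acetate | CCOC(=O)C[C@H]1C(C)(C)[C@H](OC(C)=O)CC[C@]1(C)O
F4 | step 12 | (1S,2S,4R)-4-[(tert-butyldimethylsilyl)oxy]-1,3,3-trimethyl-2-(prop-2-en-1-yl)cyclohexyl 2-(diethoxyphosphoryl)propanoate (epimers at the phosphonate carbon) | C=CC[C@H]1C(C)(C)[C@H](O[Si](C)(C)C(C)(C)C)CC[C@]1(C)OC(=O)C(C)P(=O)(OCC)OCC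
F5 | step 12 | (1S,2S,4R)-4-[(tert-butyldimethylsilyl)oxy]-1,3,3-trimethyl-2-(2-oxoethyl)cyclohexyl 2-(diethoxyphosphoryl)propanoate (epimers at the phosphonate carbon) | O=CC[C@H]1C(C)(C)[C@H](O[Si](C)(C)C(C)(C)C)CC[C@]1(C)OC(=O)C(C)P(=O)(OCC)OCC
F6 | step 16 | (2R,5aS,7R,9aS)-2-(bromomethyl)-3,6,6,9a-tetramethyl-2,5,5a,6,7,8,9,9a-octahydro-1-benzoxepin-7-yl trifluoromethanesulfonate | CC1=CC[C@H]2C(C)(C)[C@H](OS(=O)(=O)C(F)(F)F)CC[C@]2(C)O[C@H]1CBr
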